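| setting | alder | flask |
|---|---|---|
| free monomer | 0.20 M | 0.20 M |
| protic impurity | 0.20 M | 0.200 M |
| initiator | 10 mol% | 10 mol% |
| remark | the very flask that is asked about, followed so far |  |
| time |  | 10 d |

- alder (time / h: monomer in chains / %, free monomer / %): 6.00: 5.2, 73.4; 12.0: 10.5, 58.2; 15.0: 12.4, 49.2; 25.0: 18.5, 35.1; 30.0: 18.2, 29.0

(scatter of a reading: 1 percentage point)

1. average number of monomer units in a chain (chains begun, living or dead) at 10 d
2. part of the free monomer that has reacted at 10 d

- the average divides the monomer in chains by the number of chains begun, living and dead together
- the earlier runs do not show the number of chains; that part of a forecast is a guess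

- Start with a subtraction: the free monomer gone from the flask is the charge minus the reading, and monomer in chains stands beside it, so you can divide one by the other without assuming any mechanism.
- At 30.0 h that gives 25.6%, about a quarter: this is the chain share, monomer in chains over free monomer reacted, a selectivity.
- Now turn the question round: for chains to take as much free monomer as goes elsewhere, the share would have to be 0.5, the even line of your scale.
- The same reading would then show 35.5% in chains, and it shows 18.2%, a gap of 17 percentage points with a scatter of 1 point on each reading.
- The first reading gives a share of 19.5% and the fourth 28.5%, both on the same side of the even line.
- My own reckoning: if the free monomer reacts to the end at this share and each initiator begins one chain, the average is the share over the loading, 2.56.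
- The forecast says 3 for the average, above my figure, and 98% for the part reacted, and warns: “The chain count is a guess: transfer would lower it, slow initiation raise it.”
- The flask gives 5.81 and 95.4% at 10.0 d.

    free monomer + living end → monomer in chains + living end, rate k1*[living end]*[free monomer] (k = 0.0420 M⁻¹ min⁻¹)
    free monomer + initiator → living end + monomer in chains (k = 0.00740 M⁻¹ min⁻¹)
    protic impurity + free monomer → quenched substrate (k = 0.00370 M⁻¹ min⁻¹)
    monomer in chains + living end → free monomer + living end, rate k4*[living end] as long as [monomer in chains] is above zero (k = 6.50 × 10⁻⁴ min⁻¹)
    2 initiator → spent initiator (k = 0.170 M⁻¹ min⁻¹)

- That average is twice the forecast's, and in this flask c(living end) stands at 0.00648 M, a third of the 0.0200 M of initiator charged. The chain share here has come to 19.8%, below the even line. The neighbour flask charged with 0.80 M of free monomer, holding 0.250 equiv of protic impurity, reaches a share of 76.0%, above that line, with an average of 20.9.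

The runs were computed on assumed constants, noise included.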